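The 13-membered 1,5,9-triazacyclotridecan-4-one ring holds a β-amino amide, N1–C2–C3–C4(=O). Folding N1 onto C4 turns it into an azetidin-2-one, in which C2 becomes the carbon of a non-enolisable cyclic acylimine. The side chain is cut off at C2–C1′ and brought in as an enantiopure enyne. In one operation a copper/pybox acetylide adds to azet-2(3H)-one, released from racemic 4-acetoxyazetidin-2-one. The C–C bond forms, C2 is set enantioconvergently, and a strained N1–C4 bond absent from the target is stored. That bond later breaks in a 4→9→13 transamidative ring expansion relayed by N9. Z-selective semireduction of the alkyne finishes the diene.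

Key step: step 4

Remark on numbering: target ring atoms are N1, C2 (stereocentre), C3, C4 (C=O), N5, C6–C8, N9 (acetyl), C10–C13. Side-chain atoms are C1′–C7′, counted from the ring.
Remark on chemistry: (R)-pent-1-yn-3-ol is assumed to be purchased as the single enantiomer.
Remark on chemistry: the sense of induction of the pybox ligand on the azetinone is not known. The enantiomer of Ph-pybox that favours the drawn epimer is meant, and the first run shows which that is.

Step 1
Reactants: 1 (R)-pent-1-yn-3-ol
Product: 2 (R)-tert-butyldimethyl(pent-1-yn-3-yloxy)silane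
Conditions: TBSCl, imidazole, DMF, 0 °C to rt
Reagents that add atoms: tert-butyldimethylsilyl chloride, CC(C)(C)[Si](C)(C)Cl
Why: Standard silyl ether formation masks the carbinol against the organometallic steps and against O-addition to the acylimine of step 4, and leaves the stereocentre untouched.

Step 2
Reactants: 2 (R)-tert-butyldimethyl(pent-1-yn-3-yloxy)silane
Product: 4 (R,E)-tert-butyl[(1-iodopent-1-en-3-yl)oxy]dimethylsilane, via alkenylzirconocene chloride 3 (not isolated)
Conditions: Cp2Zr(H)Cl, CH2Cl2, rt, dark; then I2, THF, 0 °C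
Reagents that add atoms: iodine, II
Why: Schwartz hydrozirconation adds H and Zr syn with zirconium on the terminal carbon, and iodinolysis with retention should give the E-alkenyl iodide only.

Step 3
Reactants: 4 (R,E)-tert-butyl[(1-iodopent-1-en-3-yl)oxy]dimethylsilane; 5 ethynylmagnesium bromide
Product: 7 (R,E)-tert-butyl(hept-4-en-6-yn-3-yloxy)dimethylsilane, via ethynylzinc bromide 6 (not isolated)
Conditions: 5, ZnBr2, THF, 0 °C; then 4, Pd(PPh3)4 (5 mol %), THF, rt
Reagents that add atoms: none
Why: Negishi coupling of an alkenyl iodide with an excess of ethynylzinc bromide proceeds with retention of the E geometry and should deliver the terminal enyne directly, without a silyl detour.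

Step 4
Reactants: 7 (R,E)-tert-butyl(hept-4-en-6-yn-3-yloxy)dimethylsilane; 8 (±)-4-acetoxyazetidin-2-one
Product: 11 (4R)-4-[(3E,5R)-5-(tert-butyldimethylsilyloxy)hept-3-en-1-yn-1-yl]azetidin-2-one, via copper acetylide 9 (not isolated), via azetinone 10 (not isolated)
Conditions: Cu(MeCN)4PF6 (10 mol %), Ph-pybox (12 mol %; the enantiomer that gives the 4R epimer), iPr2NEt (2 equiv), 4 Å MS, CH2Cl2, −20 °C to rt, argon
Reagents that add atoms: none
Why: Proposed new method: iPr2NEt triggers E1cB loss of acetate from either enantiomer of 8 to give the planar, non-enolisable four-membered N-acylimine 10, while 7 is metalated to the pybox-bound monovalent copper acetylide 9; 9 adds to the C=N carbon of copper-coordinated 10, and protonation of the resulting copper amidate releases 11 and the catalyst. The closest known reaction types are the non-selective displacement of 4-acyloxy- and 4-sulfonylazetidin-2-ones by magnesium or aluminium acetylides through the same azetinone, and the copper/pybox- or copper/bis(oxazoline)-catalysed enantioselective addition of terminal alkynes to imines and N-acyliminium ions; their combination on an azetinone has not been shown. No ring is closed: the azetidinone ring comes from 8 and is kept as the strained acyl donor for step 6. The only new stereocentre, C4 of 11 (C2 of the target), is controlled by the ligand, whose phenyl groups leave one face of N-bound 10 open; the process is enantioconvergent because the stereocentre of 8 is erased in 10, and the remote C5′ centre of 7 should have no influence. The step needs attack at C4 rather than at the lactam carbonyl, which the acylimine LUMO and the ring strain secure, and it needs the absence of competing O- and N-nucleophiles, which the silyl ether of 7, the molecular sieves and the slow release of 10 secure.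

Step 5
Reactants: 11 (4R)-4-[(3E,5R)-5-(tert-butyldimethylsilyloxy)hept-3-en-1-yn-1-yl]azetidin-2-one; 12 1,4-dibromobutane
Product: 14 (4R)-1-(4-bromobutyl)-4-[(3E,5R)-5-(tert-butyldimethylsilyloxy)hept-3-en-1-yn-1-yl]azetidin-2-one, via sodium lactamate 13 (not isolated)
Conditions: NaH (1.0 equiv), DMF, 0 °C; then added to 12 (4 equiv), DMF, 0 °C to rt
Reagents that add atoms: none
Why: SN2 N-alkylation of the lactam sodium salt with an excess of the dibromide should stop at mono-substitution, and one equivalent of NaH removes only the N–H proton, so C4 is not epimerised.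

Step 6
Reactants: 14 (4R)-1-(4-bromobutyl)-4-[(3E,5R)-5-(tert-butyldimethylsilyloxy)hept-3-en-1-yn-1-yl]azetidin-2-one; 15 propane-1,3-diamine
Product: 18 (2R)-2-[(3E,5R)-5-(tert-butyldimethylsilyloxy)hept-3-en-1-yn-1-yl]-1,5,9-triazacyclotridecan-4-one, via triamine lactam 16 (not isolated), via nine-membered lactam 17 (not isolated)
Conditions: 15 (20 equiv, neat), rt, then excess 15 removed in vacuo; 2-hydroxypyridine (20 mol %), toluene (0.02 M), 110 °C; aq K2CO3 work-up
Reagents that add atoms: none
Why: Excess 15 displaces bromide (SN2), N9 then attacks the strained lactam carbonyl through a seven-membered transition state and collapse of the bicyclic tetrahedral intermediate cleaves N1–C4 (4→9), and the pendant primary amine repeats the transamidation through a six-membered transition state (9→13, Zip-type ring expansion), each stage being driven by loss of ring strain and ending in the secondary lactam without touching C2.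

Step 7
Reactants: 18 (2R)-2-[(3E,5R)-5-(tert-butyldimethylsilyloxy)hept-3-en-1-yn-1-yl]-1,5,9-triazacyclotridecan-4-one
Product: 19 (2R)-9-acetyl-2-[(3E,5R)-5-(tert-butyldimethylsilyloxy)hept-3-en-1-yn-1-yl]-1,5,9-triazacyclotridecan-4-one
Conditions: Ac2O (1.0 equiv), Et3N, CH2Cl2, −78 to −20 °C
Reagents that add atoms: acetic anhydride, CC(=O)OC(C)=O
Why: Site-selective N-acylation is expected because N9 is an unhindered dialkylamine, N1 is α-branched and made less basic by the propargylic alkyne, and N5 is an amide.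

Step 8
Reactants: 19 (2R)-9-acetyl-2-[(3E,5R)-5-(tert-butyldimethylsilyloxy)hept-3-en-1-yn-1-yl]-1,5,9-triazacyclotridecan-4-one
Product: 20 (2R)-9-acetyl-2-[(1Z,3E,5R)-5-(tert-butyldimethylsilyloxy)hepta-1,3-dien-1-yl]-1,5,9-triazacyclotridecan-4-one
Conditions: Zn(Cu/Ag) from Zn dust, Cu(OAc)2 and AgNO3, MeOH/H2O 1:1, 35 °C, argon, dark; aq NH3/EDTA work-up
Reagents that add atoms: none
Why: The Boland reduction delivers two hydrogens syn to a conjugated, heteroatom-activated triple bond and leaves alkenes, amides and silyl ethers alone, so the 1′Z alkene should form beside the untouched 3′E alkene.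

Step 9
Reactants: 20 (2R)-9-acetyl-2-[(1Z,3E,5R)-5-(tert-butyldimethylsilyloxy)hepta-1,3-dien-1-yl]-1,5,9-triazacyclotridecan-4-one
Product: 21 (2R)-9-acetyl-2-[(1Z,3E,5R)-5-hydroxyhepta-1,3-dien-1-yl]-1,5,9-triazacyclotridecan-4-one
Conditions: TBAF, THF, 0 °C to rt
Reagents that add atoms: none
Why: Fluoride-induced desilylation under non-acidic conditions avoids ionisation of the dienylic alcohol and touches neither stereocentre nor alkene geometry.

Compound list
1 | (R)-pent-1-yn-3-ol | CC[C@@H](O)C#C | starting material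
2 | (R)-tert-butyldimethyl(pent-1-yn-3-yloxy)silane | CC[C@@H](O[Si](C)(C)C(C)(C)C)C#C | intermediate
3 | chlorobis(cyclopentadienyl)[(1E,3R)-3-(tert-butyldimethylsilyloxy)pent-1-en-1-yl]zirconium (cyclopentadienyl rings drawn σ-bound) | CC[C@@H](O[Si](C)(C)C(C)(C)C)/C=C/[Zr](Cl)(C1C=CC=C1)C1C=CC=C1 | intermediate
4 | (R,E)-tert-butyl[(1-iodopent-1-en-3-yl)oxy]dimethylsilane | CC[C@@H](O[Si](C)(C)C(C)(C)C)/C=C/I | intermediate
5 | ethynylmagnesium bromide | C#C[Mg]Br | starting material
6 | ethynylzinc bromide | C#C[Zn]Br | intermediate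
7 | (R,E)-tert-butyl(hept-4-en-6-yn-3-yloxy)dimethylsilane | CC[C@@H](O[Si](C)(C)C(C)(C)C)/C=C/C#C | intermediate
8 | (±)-4-acetoxyazetidin-2-one | CC(=O)OC1CC(=O)N1 | starting material
9 | monovalent copper acetylide of 7 (pybox ligand not drawn) | CC[C@@H](O[Si](C)(C)C(C)(C)C)/C=C/C#C[Cu] | intermediate
10 | azet-2(3H)-one (azetinone) | O=C1CC=N1 | intermediate
11 | (4R)-4-[(3E,5R)-5-(tert-butyldimethylsilyloxy)hept-3-en-1-yn-1-yl]azetidin-2-one | CC[C@@H](O[Si](C)(C)C(C)(C)C)/C=C/C#C[C@H]1CC(=O)N1 | intermediate
12 | 1,4-dibromobutane | BrCCCCBr | starting material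
13 | sodium salt of 11 (N-deprotonated) | CC[C@@H](O[Si](C)(C)C(C)(C)C)/C=C/C#C[C@H]1CC(=O)[N-]1.[Na+] | intermediate
14 | (4R)-1-(4-bromobutyl)-4-[(3E,5R)-5-(tert-butyldimethylsilyloxy)hept-3-en-1-yn-1-yl]azetidin-2-one | CC[C@@H](O[Si](C)(C)C(C)(C)C)/C=C/C#C[C@H]1CC(=O)N1CCCCBr | intermediate
15 | propane-1,3-diamine | NCCCN | starting material
16 | (4R)-1-{4-[(3-aminopropyl)amino]butyl}-4-[(3E,5R)-5-(tert-butyldimethylsilyloxy)hept-3-en-1-yn-1-yl]azetidin-2-one | CC[C@@H](O[Si](C)(C)C(C)(C)C)/C=C/C#C[C@H]1CC(=O)N1CCCCNCCCN | intermediate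
17 | (4R)-1-(3-aminopropyl)-4-[(3E,5R)-5-(tert-butyldimethylsilyloxy)hept-3-en-1-yn-1-yl]-1,5-diazonan-2-one | CC[C@@H](O[Si](C)(C)C(C)(C)C)/C=C/C#C[C@H]1CC(=O)N(CCCN)CCCCN1 | intermediate
18 | (2R)-2-[(3E,5R)-5-(tert-butyldimethylsilyloxy)hept-3-en-1-yn-1-yl]-1,5,9-triazacyclotridecan-4-one | CC[C@@H](O[Si](C)(C)C(C)(C)C)/C=C/C#C[C@H]1CC(=O)NCCCNCCCCN1 | intermediate
19 | (2R)-9-acetyl-2-[(3E,5R)-5-(tert-butyldimethylsilyloxy)hept-3-en-1-yn-1-yl]-1,5,9-triazacyclotridecan-4-one | CC[C@@H](O[Si](C)(C)C(C)(C)C)/C=C/C#C[C@H]1CC(=O)NCCCN(C(C)=O)CCCCN1 | intermediate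
20 | (2R)-9-acetyl-2-[(1Z,3E,5R)-5-(tert-butyldimethylsilyloxy)hepta-1,3-dien-1-yl]-1,5,9-triazacyclotridecan-4-one | CC[C@@H](O[Si](C)(C)C(C)(C)C)/C=C/C=C\[C@H]1CC(=O)NCCCN(C(C)=O)CCCCN1 | intermediate
21 | (2R)-9-acetyl-2-[(1Z,3E,5R)-5-hydroxyhepta-1,3-dien-1-yl]-1,5,9-triazacyclotridecan-4-one | CC[C@@H](O)/C=C/C=C\[C@H]1CC(=O)NCCCN(C(C)=O)CCCCN1 | target

Total step count: 9. Longest linear sequence: 9 steps (1 to 21). Compounds 5, 8, 12 and 15 are bought.

Steps most likely to fail

Step 4 (new method).
- What may go wrong: weak facial discrimination on the small, flat acylimine; slow release of the acylimine by the amine base; capture of the acylimine by the N–H of product already formed; oxidative homocoupling of the alkyne.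
- Fallback: known chemistry that forms the same bond, setting out from 7 and 8 and coming back at 11.
- 7 is deprotonated with EtMgBr in THF to the alkynylmagnesium bromide of 7 F1.
- Two equivalents of F1 are combined with 8 at −20 °C to rt. The first acts as base and the second as nucleophile, which is the established substitution of 4-acyloxyazetidinones by metal acetylides.
- Without a ligand both C4 configurations should form, namely 11 and the (4S)-epimer of 11 F2.
- Because 7 is a single enantiomer, these are diastereomers, and 11 is secured by preparative HPLC. Catalyst control is thus traded for separation.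

Step 6.
- What may go wrong: stalling after the amination or at the nine-membered stage; intermolecular aminolysis of the β-lactam by the excess diamine; oligomerisation during heating.
- Fallback: sets out from 11 and comes back at 19. The ring is closed at N1–C13 instead of by acyl transfer, and the acetyl group is brought in with the chain.
- 4-Aminobutan-1-ol is added to acrylonitrile to give 3-[(4-hydroxybutyl)amino]propanenitrile F3.
- F3 is N-acetylated (Ac2O, MeOH) to N-(2-cyanoethyl)-N-(4-hydroxybutyl)acetamide F4.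
- F4 is hydrogenated (Raney Ni, H2, NH3/MeOH) to N-(3-aminopropyl)-N-(4-hydroxybutyl)acetamide F5.
- 11 is sulfonylated (LiHMDS, 2-nitrobenzenesulfonyl chloride, THF, −78 °C) to the activated N-nosyl lactam F6.
- F5 opens F6 at the carbonyl at rt to the seco hydroxy sulfonamide F7.
- Fukuyama–Mitsunobu cyclisation (PPh3, DIAD, toluene, high dilution) should give the N1-nosyl macrocycle F8.
- PhSH/K2CO3 in DMF frees N1 to give 19.

Step 8.
- What may go wrong: passivation of the zinc surface by the chelating polyamine; incomplete conversion; over-reduction; Z-to-E drift during a long reaction.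
- Fallback: sets out from 11 and comes back at 20. The semireduction is moved forward to the neutral, non-chelating lactam.
- 11 is reduced with Zn(Cu/Ag) to the (Z,E)-dienyl lactam F9.
- F9 is converted with NaH into the sodium salt of the dienyl lactam F10, which is alkylated with 12 to the N-(4-bromobutyl) dienyl lactam F11.
- Treatment with 15 as in step 6 passes through the dienyl triamine lactam F12 and the dienyl nine-membered lactam F13 to the N9-unsubstituted dienyl macrocycle F14.
- Acetylation of F14 as in step 7 gives 20.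

Further compounds
F1 | step 4 | alkynylmagnesium bromide of 7 | CC[C@@H](O[Si](C)(C)C(C)(C)C)/C=C/C#C[Mg]Br
F2 | step 4 | (4S)-epimer of 11, (4S)-4-[(3E,5R)-5-(tert-butyldimethylsilyloxy)hept-3-en-1-yn-1-yl]azetidin-2-one | CC[C@@H](O[Si](C)(C)C(C)(C)C)/C=C/C#C[C@@H]1CC(=O)N1
F3 | step 6 | 3-[(4-hydroxybutyl)amino]propanenitrile | N#CCCNCCCCO
F4 | step 6 | N-(2-cyanoethyl)-N-(4-hydroxybutyl)acetamide | CC(=O)N(CCC#N)CCCCO
F5 | step 6 | N-(3-aminopropyl)-N-(4-hydroxybutyl)acetamide | CC(=O)N(CCCN)CCCCO
F6 | step 6 | N-nosyl lactam, (4R)-4-[(3E,5R)-5-(tert-butyldimethylsilyloxy)hept-3-en-1-yn-1-yl]-1-(2-nitrophenylsulfonyl)azetidin-2-one | CC[C@@H](O[Si](C)(C)C(C)(C)C)/C=C/C#C[C@H]1CC(=O)N1S(=O)(=O)c1ccccc1[N+](=O)[O-]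
F7 | step 6 | seco hydroxy sulfonamide, (3R,6E,8R)-N-{3-[acetyl(4-hydroxybutyl)amino]propyl}-8-(tert-butyldimethylsilyloxy)-3-(2-nitrophenylsulfonylamino)dec-6-en-4-ynamide | CC[C@@H](O[Si](C)(C)C(C)(C)C)/C=C/C#C[C@@H](CC(=O)NCCCN(C(C)=O)CCCCO)NS(=O)(=O)c1ccccc1[N+](=O)[O-]
F8 | step 6 | N1-nosyl macrocycle, (2R)-9-acetyl-2-[(3E,5R)-5-(tert-butyldimethylsilyloxy)hept-3-en-1-yn-1-yl]-1-(2-nitrophenylsulfonyl)-1,5,9-triazacyclotridecan-4-one | CC[C@@H](O[Si](C)(C)C(C)(C)C)/C=C/C#C[C@H]1CC(=O)NCCCN(C(C)=O)CCCCN1S(=O)(=O)c1ccccc1[N+](=O)[O-]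
F9 | step 8 | (Z,E)-dienyl lactam, (4R)-4-[(1Z,3E,5R)-5-(tert-butyldimethylsilyloxy)hepta-1,3-dien-1-yl]azetidin-2-one | CC[C@@H](O[Si](C)(C)C(C)(C)C)/C=C/C=C\[C@H]1CC(=O)N1
F10 | step 8 | sodium salt of the dienyl lactam | CC[C@@H](O[Si](C)(C)C(C)(C)C)/C=C/C=C\[C@H]1CC(=O)[N-]1.[Na+]
F11 | step 8 | N-(4-bromobutyl) dienyl lactam | CC[C@@H](O[Si](C)(C)C(C)(C)C)/C=C/C=C\[C@H]1CC(=O)N1CCCCBr
F12 | step 8 | dienyl triamine lactam | CC[C@@H](O[Si](C)(C)C(C)(C)C)/C=C/C=C\[C@H]1CC(=O)N1CCCCNCCCN
F13 | step 8 | dienyl nine-membered lactam | CC[C@@H](O[Si](C)(C)C(C)(C)C)/C=C/C=C\[C@H]1CC(=O)N(CCCN)CCCCN1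
F14 | step 8 | N9-unsubstituted dienyl macrocycle | CC[C@@H](O[Si](C)(C)C(C)(C)C)/C=C/C=C\[C@H]1CC(=O)NCCCNCCCCN1
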